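**Strategy**

Everything rests on cutting ring C at O1–C8a and C4–C4a, two bonds to neighbouring carbons of ring A. Because the C5 oxygen sits beside C4a, an aryne across C4a–C8a should take an alkoxide at C8a and leave a carbanion at C4a that closes on an amide carbonyl, so one operation joins both halves and forms ring C without touching the C2 carbinol set beforehand. The aryne precursor is a prenylated ortho-silylaryl triflate built on 5-methoxyresorcinol; its partner is an (S)-β-silyloxy N-methoxy-N-methylamide, the silyl ether standing in for the free hydroxyl so that no O–H proton can quench the aryl anion.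

Key step: step 11

Remark on the chemistry: C2 of the target is S (O1 > C1′ > C3 > H) and is the same atom as the carbinol carbon of the amide partner, which is also S. The annulation breaks no bond at that carbon, so the ketone reduction in step 9 alone sets the configuration. The structures of both annulation partners and of the annulation product were re-derived atom by atom and needed no correction.

**Route**

Step 1
Reactants: 1 5-methoxyresorcinol
Product: 2 5-methoxy-1,3-phenylene bis(N-isopropylcarbamate)
Conditions: i-PrNCO (2.5 equiv), Et3N (0.2 equiv), CH2Cl2, rt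
Reagents that add atoms: isopropyl isocyanate, CC(C)N=C=O
Why: amine-catalysed addition of both phenolic hydroxyls to the isocyanate (carbamoylation) is clean chemistry and keeps the ring symmetric, so no statistical monoprotection is needed at the outset.

Step 2
Reactants: 2 5-methoxy-1,3-phenylene bis(N-isopropylcarbamate)
Product: 6 5-methoxy-2-(trimethylsilyl)-1,3-phenylene bis(N-isopropylcarbamate), via bis(N-silyl) carbamate 3 (not isolated), via aryllithium 4 (not isolated), via C-silylated bis(N-silyl) carbamate 5 (not isolated)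
Conditions: TBSOTf (2.2 equiv), TMEDA (2.2 equiv), Et2O, 0 °C → rt; TMEDA (3 equiv), n-BuLi (3.3 equiv), −78 °C; TMSCl (4 equiv), −78 °C → rt; MeOH, aq. NaHSO4
Reagents that add atoms: chlorotrimethylsilane, C[Si](C)(C)Cl
Why: directed ortho-metalation of the carbamate N-silylated in the flask: the carbon between the two carbamates is the only one flanked by two strong directing groups, so the site of lithiation and silylation is fixed by symmetry, and the N–Si bonds are hydrolysed in the work-up.

Step 3
Reactants: 6 5-methoxy-2-(trimethylsilyl)-1,3-phenylene bis(N-isopropylcarbamate)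
Product: 7 3-hydroxy-5-methoxy-2-(trimethylsilyl)phenyl N-isopropylcarbamate
Conditions: DBU (1.1 equiv), Et2NH (1.0 equiv), MeCN, 40 °C; pH 5 buffer work-up
Reagents that add atoms: none
Why: base-induced E1cB cleavage of an N-monoalkyl aryl carbamate (the isocyanate is caught by Et2NH) is mild; the two carbamates are equivalent, so either cleavage gives the same phenol, and with the amine as limiting reagent and the second cleavage having to expel a more electron-rich aryloxide the reaction should stop largely at the mono-phenol, with bis-carbamate and diol recyclable.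

Step 4
Reactants: 7 3-hydroxy-5-methoxy-2-(trimethylsilyl)phenyl N-isopropylcarbamate
Product: 8 5-methoxy-3-(methoxymethoxy)-2-(trimethylsilyl)phenyl N-isopropylcarbamate
Conditions: MOMCl (1.5 equiv), i-Pr2NEt (2.5 equiv), CH2Cl2, 0 °C → rt
Reagents that add atoms: chloromethyl methyl ether, COCCl
Why: O-alkylation of the phenol (acetal formation under amine base) is chemoselective over the carbamate N–H, and the buffered medium protects the electron-rich aryl–silicon bond from protodesilylation.

Step 5
Reactants: 8 5-methoxy-3-(methoxymethoxy)-2-(trimethylsilyl)phenyl N-isopropylcarbamate; 9 prenyl bromide (1-bromo-3-methylbut-2-ene)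
Product: 13 3-methoxy-5-(methoxymethoxy)-2-(3-methylbut-2-en-1-yl)-6-(trimethylsilyl)phenyl N-isopropylcarbamate, via N-silyl carbamate 10 (not isolated), via aryllithium 11 (not isolated), via N-silyl prenyl carbamate 12 (not isolated)
Conditions: TBSOTf (1.1 equiv), TMEDA (1.1 equiv), Et2O, 0 °C → rt; TMEDA (2 equiv), n-BuLi (2.2 equiv), −78 °C; CuBr·SMe2 (10 mol %), prenyl bromide (3 equiv), −78 → 0 °C; MeOH, aq. NaHSO4, 0 °C
Reagents that add atoms: none
Why: second directed ortho-metalation: the N-silylated carbamate is the strongest directing group left and its only free ortho carbon lies between it and the methoxy group, so lithiation there and copper-catalysed SN2 alkylation at low temperature (before any anionic Fries shift) should place the prenyl group at the future C8.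

Step 6
Reactants: 13 3-methoxy-5-(methoxymethoxy)-2-(3-methylbut-2-en-1-yl)-6-(trimethylsilyl)phenyl N-isopropylcarbamate
Product: 15 3-methoxy-5-(methoxymethoxy)-2-(3-methylbut-2-en-1-yl)-6-(trimethylsilyl)phenyl trifluoromethanesulfonate, via phenol 14 (not isolated)
Conditions: DBU (1.5 equiv), Et2NH (1.2 equiv), MeCN, 40 °C; then PhNTf2 (1.5 equiv), rt
Reagents that add atoms: N-phenylbis(trifluoromethanesulfonimide), O=S(=O)(N(c1ccccc1)S(=O)(=O)C(F)(F)F)C(F)(F)F
Why: the same E1cB carbamate cleavage frees the hindered phenoxide, which is triflated in the same flask by the mild sulfonyl-transfer reagent under conditions that spare the MOM ether, the prenyl group and the aryl–silicon bond.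

Step 7
Reactants: 16 methyl 3,4-dihydroxybenzoate
Product: 17 methyl 3,4-bis(methoxymethoxy)benzoate
Conditions: MOMCl (3 equiv), i-Pr2NEt (4 equiv), CH2Cl2, 0 °C → rt
Reagents that add atoms: chloromethyl methyl ether, COCCl
Why: standard double MOM protection of a catechol by O-alkylation, which also removes the acidic protons before the enolate chemistry.

Step 8
Reactants: 17 methyl 3,4-bis(methoxymethoxy)benzoate; 18 N-methoxy-N-methylacetamide
Product: 20 3-[3,4-bis(methoxymethoxy)phenyl]-N-methoxy-N-methyl-3-oxopropanamide, via lithium enolate 19 (not isolated)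
Conditions: 18 (2.2 equiv), LDA (2.2 equiv), THF, −78 °C; then 17, −78 → −20 °C; AcOH quench
Reagents that add atoms: none
Why: crossed Claisen condensation: the amide enolate acylates the non-enolisable aryl ester, and the second equivalent of enolate deprotonates the β-keto amide formed, which drives the reaction and shields the product from further addition.

Step 9
Reactants: 20 3-[3,4-bis(methoxymethoxy)phenyl]-N-methoxy-N-methyl-3-oxopropanamide
Product: 21 (S)-3-[3,4-bis(methoxymethoxy)phenyl]-3-hydroxy-N-methoxy-N-methylpropanamide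
Conditions: RuCl[(S,S)-TsDPEN](p-cymene) (1 mol %), HCO2H/Et3N (5:2), DMF, 30 °C
Reagents that add atoms: none
Why: Noyori–Ikariya asymmetric transfer hydrogenation of an aryl ketone; the (S,S)-ligand delivers hydride to the face that gives the (S)-carbinol of aryl alkyl ketones (aryl outranks CH2C(O)N as it outranks methyl), which sets the only stereocentre of the target, the future C2.

Step 10
Reactants: 21 (S)-3-[3,4-bis(methoxymethoxy)phenyl]-3-hydroxy-N-methoxy-N-methylpropanamide
Product: 22 (S)-3-[3,4-bis(methoxymethoxy)phenyl]-N-methoxy-N-methyl-3-(trimethylsilyloxy)propanamide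
Conditions: TMSCl (1.3 equiv), Et3N (1.6 equiv), CH2Cl2, 0 °C; filtered through basic alumina, used at once
Reagents that add atoms: chlorotrimethylsilane, C[Si](C)(C)Cl
Why: routine O-silylation of a secondary alcohol, which leaves the stereocentre untouched and turns the hydroxyl into a proton-free alkoxide source for the next step.

Step 11
Reactants: 15 3-methoxy-5-(methoxymethoxy)-2-(3-methylbut-2-en-1-yl)-6-(trimethylsilyl)phenyl trifluoromethanesulfonate; 22 (S)-3-[3,4-bis(methoxymethoxy)phenyl]-N-methoxy-N-methyl-3-(trimethylsilyloxy)propanamide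
Product: 26 (2S)-2-[3,4-bis(methoxymethoxy)phenyl]-7-methoxy-5-(methoxymethoxy)-8-(3-methylbut-2-en-1-yl)chroman-4-one, via aryne 23 (not isolated), via cesium alkoxide 24 (not isolated), via O-silyl hemiaminal 25 (not isolated)
Conditions: 15 (1.5 equiv), 22 (1.0 equiv), CsF (3 equiv), 18-crown-6 (1 equiv), THF, 0 °C → rt, sealed flask; then aq. citric acid (pH 4), 0 °C
Reagents that add atoms: none
Why: Proposed new method: fluoride removes the C-silyl group of 15 and triflate leaves to give aryne 23 across C4a–C8a, while the same fluoride unmasks silyl ether 22 as alkoxide 24 with no O–H proton in the flask; 24 adds at C8a, the aryl anion so placed at C4a attacks the amide carbonyl, and the tetrahedral adduct is expected to be re-silylated by the Me3SiF released to give 25, which keeps the ketone masked and non-basic until the mildly acidic work-up. The closest known reaction type is the fluoride-triggered aryne insertion–annulation in which an oxygen nucleophile adds and the aryl anion is caught by a neighbouring acyl group (xanthones from salicylates, chroman-4-ones from unsaturated acids), here extended to an aliphatic β-oxido N-methoxy-N-methylamide. Ring C closes by 6-exo-trig attack of the C4a carbanion on C4. No stereocentre is created: C2 is the pre-set (S)-carbinol carbon, whose C–O bond is never broken, and the masked ketone shuts off retro-oxa-Michael opening of ring C. The step needs regioselective addition to the aryne, and this is secured by the C5 methoxymethoxy group, whose inductive pull makes C8a the electrophilic carbon and stabilises the anion at C4a; this should outweigh the small steric bias of the C8 prenyl group.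

Step 12
Reactants: 26 (2S)-2-[3,4-bis(methoxymethoxy)phenyl]-7-methoxy-5-(methoxymethoxy)-8-(3-methylbut-2-en-1-yl)chroman-4-one
Product: 27 (2S)-2-(3,4-dihydroxyphenyl)-5-hydroxy-7-methoxy-8-(3-methylbut-2-en-1-yl)chroman-4-one
Conditions: 3 M aq. HCl, MeOH, 45 °C
Reagents that add atoms: none
Why: acid-catalysed methanolysis of the three aryl MOM acetals (transacetalisation to dimethoxymethane); dilute acid at moderate temperature should spare the trisubstituted alkene, which has no neighbouring free hydroxyl to cyclise onto, and does not open ring C, so C2 stays S.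

**Compound list**

1 | 5-methoxyresorcinol | COc1cc(O)cc(O)c1 | starting material
2 | 5-methoxy-1,3-phenylene bis(N-isopropylcarbamate) | COc1cc(OC(=O)NC(C)C)cc(OC(=O)NC(C)C)c1 | intermediate
3 | 5-methoxy-1,3-phenylene bis[N-isopropyl-N-(tert-butyldimethylsilyl)carbamate] | COc1cc(OC(=O)N(C(C)C)[Si](C)(C)C(C)(C)C)cc(OC(=O)N(C(C)C)[Si](C)(C)C(C)(C)C)c1 | intermediate (not isolated)
4 | 2-lithio derivative of 3 | COc1cc(OC(=O)N(C(C)C)[Si](C)(C)C(C)(C)C)c([Li])c(OC(=O)N(C(C)C)[Si](C)(C)C(C)(C)C)c1 | intermediate (not isolated)
5 | 2-(trimethylsilyl) derivative of 3 | COc1cc(OC(=O)N(C(C)C)[Si](C)(C)C(C)(C)C)c([Si](C)(C)C)c(OC(=O)N(C(C)C)[Si](C)(C)C(C)(C)C)c1 | intermediate (not isolated)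
6 | 5-methoxy-2-(trimethylsilyl)-1,3-phenylene bis(N-isopropylcarbamate) | COc1cc(OC(=O)NC(C)C)c([Si](C)(C)C)c(OC(=O)NC(C)C)c1 | intermediate
7 | 3-hydroxy-5-methoxy-2-(trimethylsilyl)phenyl N-isopropylcarbamate | COc1cc(O)c([Si](C)(C)C)c(OC(=O)NC(C)C)c1 | intermediate
8 | 5-methoxy-3-(methoxymethoxy)-2-(trimethylsilyl)phenyl N-isopropylcarbamate | COc1cc(OCOC)c([Si](C)(C)C)c(OC(=O)NC(C)C)c1 | intermediate
9 | prenyl bromide (1-bromo-3-methylbut-2-ene) | CC(C)=CCBr | starting material
10 | N-(tert-butyldimethylsilyl) derivative of 8 | COc1cc(OCOC)c([Si](C)(C)C)c(OC(=O)N(C(C)C)[Si](C)(C)C(C)(C)C)c1 | intermediate (not isolated)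
11 | 6-lithio derivative of 10 (lithium between carbamate and methoxy) | COc1cc(OCOC)c([Si](C)(C)C)c(OC(=O)N(C(C)C)[Si](C)(C)C(C)(C)C)c1[Li] | intermediate (not isolated)
12 | N-(tert-butyldimethylsilyl) derivative of 13 | COc1cc(OCOC)c([Si](C)(C)C)c(OC(=O)N(C(C)C)[Si](C)(C)C(C)(C)C)c1CC=C(C)C | intermediate (not isolated)
13 | 3-methoxy-5-(methoxymethoxy)-2-(3-methylbut-2-en-1-yl)-6-(trimethylsilyl)phenyl N-isopropylcarbamate | COc1cc(OCOC)c([Si](C)(C)C)c(OC(=O)NC(C)C)c1CC=C(C)C | intermediate
14 | 3-methoxy-5-(methoxymethoxy)-2-(3-methylbut-2-en-1-yl)-6-(trimethylsilyl)phenol | COc1cc(OCOC)c([Si](C)(C)C)c(O)c1CC=C(C)C | intermediate (not isolated)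
15 | 3-methoxy-5-(methoxymethoxy)-2-(3-methylbut-2-en-1-yl)-6-(trimethylsilyl)phenyl trifluoromethanesulfonate | COc1cc(OCOC)c([Si](C)(C)C)c(OS(=O)(=O)C(F)(F)F)c1CC=C(C)C | intermediate
16 | methyl 3,4-dihydroxybenzoate | COC(=O)c1ccc(O)c(O)c1 | starting material
17 | methyl 3,4-bis(methoxymethoxy)benzoate | COC(=O)c1ccc(OCOC)c(OCOC)c1 | intermediate
18 | N-methoxy-N-methylacetamide | CC(=O)N(C)OC | starting material
19 | lithium enolate of N-methoxy-N-methylacetamide | C=C(O[Li])N(C)OC | intermediate (not isolated)
20 | 3-[3,4-bis(methoxymethoxy)phenyl]-N-methoxy-N-methyl-3-oxopropanamide | COCOc1ccc(C(=O)CC(=O)N(C)OC)cc1OCOC | intermediate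
21 | (S)-3-[3,4-bis(methoxymethoxy)phenyl]-3-hydroxy-N-methoxy-N-methylpropanamide | O[C@H](c1ccc(OCOC)c(OCOC)c1)CC(=O)N(C)OC | intermediate
22 | (S)-3-[3,4-bis(methoxymethoxy)phenyl]-N-methoxy-N-methyl-3-(trimethylsilyloxy)propanamide | C[Si](C)(C)O[C@H](c1ccc(OCOC)c(OCOC)c1)CC(=O)N(C)OC | intermediate
23 | 5-methoxy-3-(methoxymethoxy)-6-(3-methylbut-2-en-1-yl)-1,2-didehydrobenzene (aryne across C4a–C8a) | CC(C)=CCC1=C(OC)C=C(OCOC)C#C1 | intermediate (not isolated)
24 | cesium (S)-alkoxide of 21 | [Cs+].[O-][C@H](c1ccc(OCOC)c(OCOC)c1)CC(=O)N(C)OC | intermediate (not isolated)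
25 | (2S)-2-[3,4-bis(methoxymethoxy)phenyl]-7-methoxy-4-[methoxy(methyl)amino]-5-(methoxymethoxy)-8-(3-methylbut-2-en-1-yl)-4-(trimethylsilyloxy)chromane, C4 configuration undefined | COc1cc(OCOC)c2c(c1CC=C(C)C)O[C@H](c1ccc(OCOC)c(OCOC)c1)CC2(O[Si](C)(C)C)N(C)OC | intermediate (not isolated)
26 | (2S)-2-[3,4-bis(methoxymethoxy)phenyl]-7-methoxy-5-(methoxymethoxy)-8-(3-methylbut-2-en-1-yl)chroman-4-one | COc1cc(OCOC)c2c(c1CC=C(C)C)O[C@H](c1ccc(OCOC)c(OCOC)c1)CC2=O | intermediate
27 | (2S)-2-(3,4-dihydroxyphenyl)-5-hydroxy-7-methoxy-8-(3-methylbut-2-en-1-yl)chroman-4-one | COc1cc(O)c2c(c1CC=C(C)C)O[C@H](c1ccc(O)c(O)c1)CC2=O | target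

**Step count and risks**

Total step count: 12. Longest linear sequence: 8 steps (steps 1–6, 11, 12).

Steps most likely to fail:

Step 11. What may go wrong: the aryl anion is protonated before it reaches the amide, the alkoxide adds with the reverse orientation, or the tetrahedral adduct collapses in the flask and the released base opens ring C with loss of configuration. The fallback uses known reaction types only, sets out from triflate 15 and returns at flavanone 26. Heating 15 with acetic acid and CsF in THF in a sealed tube should give, by the established aryne insertion into the C–O bond of a carboxylic acid, 1-[2-hydroxy-4-methoxy-6-(methoxymethoxy)-3-(3-methylbut-2-en-1-yl)phenyl]ethanone F1. Condensation with DMF dimethyl acetal in toluene at 90 °C gives the enaminone (E)-3-(dimethylamino)-1-[2-hydroxy-4-methoxy-6-(methoxymethoxy)-3-(3-methylbut-2-en-1-yl)phenyl]prop-2-en-1-one F2, which is cyclised with pyridinium p-toluenesulfonate to 7-methoxy-5-(methoxymethoxy)-8-(3-methylbut-2-en-1-yl)-4H-chromen-4-one F3. In parallel, commercial 4-bromocatechol is protected (MOMCl, i-Pr2NEt) as 4-bromo-1,2-bis(methoxymethoxy)benzene F4 and converted by n-BuLi and B(Oi-Pr)3 with aqueous work-up into [3,4-bis(methoxymethoxy)phenyl]boronic acid F5. Rhodium-catalysed asymmetric conjugate addition of F5 to F3 ([RhCl(C2H4)2]2, chiral diene ligand of the antipode that gives 2S, aq. KOH, dioxane) then delivers 26.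

Step 5. What may go wrong: lithiation at the carbon between the two ether groups, migration of the carbamoyl group to carbon on warming, or SN2′ alkylation giving the reverse-prenyl isomer. The fallback sets out from carbamate 8 and returns at phenol 14, which is then triflated with PhNTf2 as in the second half of step 6. Carbamate 8 is cleaved (DBU, Et2NH, MeCN, 40 °C) to 5-methoxy-3-(methoxymethoxy)-2-(trimethylsilyl)phenol F6. O-alkylation with 3-chloro-3-methylbut-1-yne (CuCl2 cat., DBU, MeCN, 0 °C) gives the tertiary propargyl ether 1-methoxy-3-(methoxymethoxy)-5-[(2-methylbut-3-yn-2-yl)oxy]-4-(trimethylsilyl)benzene F7. Semihydrogenation over Lindlar catalyst (Pd on CaCO3, lead-poisoned, quinoline, H2) gives the 1,1-dimethylallyl ether 1-methoxy-3-(methoxymethoxy)-5-[(2-methylbut-3-en-2-yl)oxy]-4-(trimethylsilyl)benzene F8. Aromatic Claisen rearrangement (N,N-diethylaniline, 130 °C) can reach only the single free ortho carbon and gives 14 with a normal prenyl group.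

Step 3. What may go wrong: cleavage runs on to the diol or stops short, so that little of the mono-phenol is obtained per pass. The fallback moves the desymmetrisation to the start; it sets out from 5-methoxyresorcinol 1 and returns at carbamate 8 by way of 10. Monoprotection of 1 (MOMCl 1 equiv, i-Pr2NEt; diol and bis-ether recycled) gives 3-methoxy-5-(methoxymethoxy)phenol F9, and i-PrNCO/Et3N gives 3-methoxy-5-(methoxymethoxy)phenyl N-isopropylcarbamate F10. N-silylation (TBSOTf, TMEDA) gives the N-silyl carbamate F11, and n-BuLi/TMEDA at −78 °C should lithiate between the carbamate and the methoxymethoxy group, the better pair of directing groups, to give aryllithium F12. TMSCl converts F12 into 10, and hydrolytic work-up gives 8; any regioisomer from lithiation on the methoxy side would have to be separated here.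

**Further compounds**

F1 | step 11 | 1-[2-hydroxy-4-methoxy-6-(methoxymethoxy)-3-(3-methylbut-2-en-1-yl)phenyl]ethanone | CC(=O)c1c(O)c(CC=C(C)C)c(OC)cc1OCOC
F2 | step 11 | (E)-3-(dimethylamino)-1-[2-hydroxy-4-methoxy-6-(methoxymethoxy)-3-(3-methylbut-2-en-1-yl)phenyl]prop-2-en-1-one | CN(C)/C=C/C(=O)c1c(O)c(CC=C(C)C)c(OC)cc1OCOC
F3 | step 11 | 7-methoxy-5-(methoxymethoxy)-8-(3-methylbut-2-en-1-yl)-4H-chromen-4-one | COc1cc(OCOC)c2c(=O)ccoc2c1CC=C(C)C
F4 | step 11 | 4-bromo-1,2-bis(methoxymethoxy)benzene | COCOc1ccc(Br)cc1OCOC
F5 | step 11 | [3,4-bis(methoxymethoxy)phenyl]boronic acid | COCOc1ccc(B(O)O)cc1OCOC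
F6 | step 5 | 5-methoxy-3-(methoxymethoxy)-2-(trimethylsilyl)phenol | COc1cc(O)c([Si](C)(C)C)c(OCOC)c1
F7 | step 5 | 1-methoxy-3-(methoxymethoxy)-5-[(2-methylbut-3-yn-2-yl)oxy]-4-(trimethylsilyl)benzene | COc1cc(OC(C)(C)C#C)c([Si](C)(C)C)c(OCOC)c1
F8 | step 5 | 1-methoxy-3-(methoxymethoxy)-5-[(2-methylbut-3-en-2-yl)oxy]-4-(trimethylsilyl)benzene | COc1cc(OC(C)(C)C=C)c([Si](C)(C)C)c(OCOC)c1
F9 | step 3 | 3-methoxy-5-(methoxymethoxy)phenol | COCOc1cc(O)cc(OC)c1
F10 | step 3 | 3-methoxy-5-(methoxymethoxy)phenyl N-isopropylcarbamate | COCOc1cc(OC(=O)NC(C)C)cc(OC)c1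
F11 | step 3 | 3-methoxy-5-(methoxymethoxy)phenyl N-isopropyl-N-(tert-butyldimethylsilyl)carbamate | COCOc1cc(OC(=O)N(C(C)C)[Si](C)(C)C(C)(C)C)cc(OC)c1
F12 | step 3 | 2-lithio derivative of F11 (lithium between carbamate and methoxymethoxy) | COc1cc(OCOC)c([Li])c(OC(=O)N(C(C)C)[Si](C)(C)C(C)(C)C)c1
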